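**Retrosynthetic overview**
- The target comes from its aryl triisopropylsilyl ether; the (1E) alkene comes from E2 dehydration of a linear homoallylic alcohol.
- Key disconnection C1'–C2' (side-chain numbering from the chroman): intermolecular carbonyl allylation of (R)-2-methyl-6-silyloxychroman-2-carbaldehyde by a (Z)-allylbarium chloride, which attacks through its α-carbon and keeps its geometry.
- The (Z)-C15 allyl chloride comes from dihydro-β-ionone (cyclohexene ring bought intact): methyl ketone → terminal alkyne → ynoate → syn addition of Me2CuLi, which sets the 3Z alkene.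
- The aldehyde comes from a tertiary alcohol by Pd-catalysed aryl C–O closure, the only ring formed in the route and closed before the fragment union; the tertiary alcohol comes from a benzylic Grignard reagent and a 2-methylglycidyl ether.
- The C2 stereocentre comes from Sharpless epoxidation of methallyl alcohol; the arene is bought intact.

Assumption: the SMILES is read as (2R) at the chroman carbon with a (1E,3Z)-diene, i.e. the chain CH2 on the trisubstituted alkene is cis to the diene carbon.

**Route**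

Step 1
Reactants: 1 2-bromo-5-hydroxybenzaldehyde
Product: 2 2-bromo-5-[(triisopropylsilyl)oxy]benzaldehyde
Conditions: iPr3SiCl (1.1 equiv), imidazole (2 equiv), DMF, rt
Reagents that add atoms: triisopropylsilyl chloride CC(C)[Si](Cl)(C(C)C)C(C)C
Why: Imidazole-promoted O-silylation of the phenol gives a bulky aryl silyl ether that should survive the hydride, organomagnesium, carbonate, hydrogenation, oxidation and organobarium steps and is removed by fluoride at the end.

Step 2
Reactants: 2 2-bromo-5-[(triisopropylsilyl)oxy]benzaldehyde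
Product: 3 {2-bromo-5-[(triisopropylsilyl)oxy]phenyl}methanol
Conditions: NaBH4, MeOH/THF, 0 °C
Reagents that add atoms: none
Why: Borohydride reduction of the aldehyde is chemoselective over the aryl bromide and the silyl ether.

Step 3
Reactants: 3 {2-bromo-5-[(triisopropylsilyl)oxy]phenyl}methanol
Product: 4 [4-bromo-3-(bromomethyl)phenoxy]triisopropylsilane
Conditions: CBr4, PPh3, CH2Cl2, 0 °C
Reagents that add atoms: carbon tetrabromide BrC(Br)(Br)Br
Why: Appel bromination converts the benzylic alcohol into the bromide under neutral conditions that leave the silyl ether and aryl bromide alone.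

Step 4
Reactants: 5 2-methylprop-2-en-1-ol (methallyl alcohol)
Product: 7 [(2R)-2-methyloxiran-2-yl]methyl 4-nitrobenzoate, via (S)-2-methylglycidol 6 (not isolated)
Conditions: Ti(OiPr)4 (5 mol%), L-(+)-diisopropyl tartrate (6 mol%), cumene hydroperoxide, 4 Å sieves, CH2Cl2, −20 °C; then P(OMe)3; Et3N, 4-nitrobenzoyl chloride, 0 °C; recrystallisation
Reagents that add atoms: cumene hydroperoxide CC(C)(OO)c1ccccc1; 4-nitrobenzoyl chloride O=C(Cl)c1ccc(cc1)[N+](=O)[O-]
Why: Catalytic Sharpless asymmetric epoxidation with the titanium L-tartrate catalyst delivers oxygen to one face of the allylic alcohol and sets the epoxide carbon that becomes C2 of the chroman, and acylation in the flask gives a crystalline ester that can be recrystallised to about 98% ee or better.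

Step 5
Reactants: 7 [(2R)-2-methyloxiran-2-yl]methyl 4-nitrobenzoate
Product: 6 (S)-2-methylglycidol
Conditions: K2CO3 (0.1 equiv), MeOH, 0 °C; cold concentration, bulb-to-bulb distillation
Reagents that add atoms: none
Why: Base-catalysed transesterification (methanolysis) of the activated aryl ester frees the epoxy alcohol without opening the epoxide or touching the stereocentre.

Step 6
Reactants: 6 (S)-2-methylglycidol
Product: 8 (2R)-2-[(benzyloxy)methyl]-2-methyloxirane
Conditions: NaH, BnBr, Bu4NI (cat.), THF, 0 °C → rt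
Reagents that add atoms: benzyl bromide BrCc1ccccc1
Why: Williamson etherification of the primary alkoxide leaves the epoxide intact; the descriptor changes from S to R only because the CIP priorities change, not the spatial arrangement.

Step 7
Reactants: 4 [4-bromo-3-(bromomethyl)phenoxy]triisopropylsilane; 8 (2R)-2-[(benzyloxy)methyl]-2-methyloxirane
Product: 10 (2R)-1-(benzyloxy)-4-{2-bromo-5-[(triisopropylsilyl)oxy]phenyl}-2-methylbutan-2-ol, via benzylic Grignard reagent 9 (not isolated)
Conditions: 4 (1.3 equiv), Mg, Et2O, 0 °C; then 8, CuI (10 mol%), THF, −30 → 0 °C; aq. NH4Cl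
Reagents that add atoms: none
Why: Magnesium inserts into the benzylic C–Br bond much faster than into the aryl C–Br bond, and the copper-catalysed SN2 epoxide opening occurs at the unsubstituted CH2, so the quaternary stereocentre is not touched and becomes the tertiary carbinol.

Step 8
Reactants: 10 (2R)-1-(benzyloxy)-4-{2-bromo-5-[(triisopropylsilyl)oxy]phenyl}-2-methylbutan-2-ol
Product: 11 {[(2R)-2-[(benzyloxy)methyl]-2-methylchroman-6-yl]oxy}triisopropylsilane
Conditions: Pd(OAc)2 (3 mol%), rac-2-(di-tert-butylphosphino)-1,1'-binaphthyl (4 mol%), Cs2CO3, toluene, 80 °C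
Reagents that add atoms: none
Why: Buchwald-type palladium-catalysed intramolecular aryl C–O coupling closes the dihydropyran ring; a tertiary alkoxide cannot undergo β-hydride elimination, and because the new bond is O–aryl the carbinol configuration is retained.

Step 9
Reactants: 11 {[(2R)-2-[(benzyloxy)methyl]-2-methylchroman-6-yl]oxy}triisopropylsilane
Product: 12 {(2R)-2-methyl-6-[(triisopropylsilyl)oxy]chroman-2-yl}methanol
Conditions: H2 (1 atm), 10% Pd/C, EtOAc, rt
Reagents that add atoms: none
Why: Hydrogenolysis removes the benzyl ether while the aryl silyl ether and the non-benzylic chroman C–O bond are inert.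

Step 10
Reactants: 12 {(2R)-2-methyl-6-[(triisopropylsilyl)oxy]chroman-2-yl}methanol
Product: 13 (2R)-2-methyl-6-[(triisopropylsilyl)oxy]chroman-2-carbaldehyde
Conditions: Dess–Martin periodinane, CH2Cl2, 0 °C → rt
Reagents that add atoms: none
Why: Dess–Martin oxidation of the neopentyl-type primary alcohol gives an aldehyde with a quaternary α-carbon that cannot enolise or epimerise.

Step 11
Reactants: 14 dihydro-β-ionone, 4-(2,6,6-trimethylcyclohex-1-en-1-yl)butan-2-one
Product: 16 2-(but-3-yn-1-yl)-1,3,3-trimethylcyclohex-1-ene, via enol phosphate 15 (not isolated)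
Conditions: LiN(iPr)2 (1.1 equiv), THF, −78 °C; ClP(O)(OEt)2, −78 °C → rt; then LiN(iPr)2 (2.3 equiv), −78 °C → rt; H2O
Reagents that add atoms: none
Why: Negishi's methyl ketone to alkyne sequence: kinetic deprotonation at the methyl group, O-phosphorylation and base-induced elimination of phosphate give the terminal alkyne with the remote tetrasubstituted alkene untouched.

Step 12
Reactants: 16 2-(but-3-yn-1-yl)-1,3,3-trimethylcyclohex-1-ene
Product: 17 methyl 5-(2,6,6-trimethylcyclohex-1-en-1-yl)pent-2-ynoate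
Conditions: nBuLi, THF, −78 °C; ClCO2Me, −78 → 0 °C
Reagents that add atoms: methyl chloroformate COC(=O)Cl
Why: C-acylation of the lithium acetylide with a chloroformate gives the ynoate cleanly.

Step 13
Reactants: 17 methyl 5-(2,6,6-trimethylcyclohex-1-en-1-yl)pent-2-ynoate
Product: 18 methyl (2Z)-3-methyl-5-(2,6,6-trimethylcyclohex-1-en-1-yl)pent-2-enoate
Conditions: Me2CuLi (1.3 equiv, from CuI and 2 MeLi), THF, −78 °C, 1 h; MeOH at −78 °C, then aq. NH4Cl
Reagents that add atoms: lithium dimethylcuprate [Li+].C[Cu-]C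
Why: Conjugate (Michael-type) syn-carbocupration of the ynoate and protonation of the vinylcopper with retention at −78 °C put the new methyl cis to H, so the chain is cis to the ester (Z, expected ≥95:5).

Step 14
Reactants: 18 methyl (2Z)-3-methyl-5-(2,6,6-trimethylcyclohex-1-en-1-yl)pent-2-enoate
Product: 19 (2Z)-3-methyl-5-(2,6,6-trimethylcyclohex-1-en-1-yl)pent-2-en-1-ol
Conditions: iBu2AlH (2.5 equiv), CH2Cl2, −78 → 0 °C; aq. potassium sodium tartrate
Reagents that add atoms: none
Why: 1,2-Reduction of the enoate by the aluminium hydride gives the allylic alcohol without touching the alkene geometry; any minor E isomer is removed here by chromatography.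

Step 15
Reactants: 19 (2Z)-3-methyl-5-(2,6,6-trimethylcyclohex-1-en-1-yl)pent-2-en-1-ol
Product: 20 2-[(3Z)-5-chloro-3-methylpent-3-en-1-yl]-1,3,3-trimethylcyclohex-1-ene
Conditions: N-chlorosuccinimide, Me2S, CH2Cl2, −20 °C; then 19, −20 → 0 °C
Reagents that add atoms: N-chlorosuccinimide ClN1C(=O)CCC1=O
Why: Corey–Kim chlorination proceeds by SN2 attack of chloride on the primary alkoxysulfonium carbon, so there is no allylic transposition and no Z/E change (as for nerol to neryl chloride).

Step 16
Reactants: 20 2-[(3Z)-5-chloro-3-methylpent-3-en-1-yl]-1,3,3-trimethylcyclohex-1-ene; 13 (2R)-2-methyl-6-[(triisopropylsilyl)oxy]chroman-2-carbaldehyde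
Product: 22 (3Z)-4-methyl-1-{(2R)-2-methyl-6-[(triisopropylsilyl)oxy]chroman-2-yl}-6-(2,6,6-trimethylcyclohex-1-en-1-yl)hex-3-en-1-ol (both C1 epimers), via allylbarium chloride 21 (not isolated)
Conditions: BaI2, lithium biphenylide LiC12H10 (2 equiv per Ba), THF, rt (activated Ba); 20 (1.4 equiv), −78 °C, 30 min; 13, −78 °C, 30 min; aq. NH4Cl
Reagents that add atoms: none
Why: Carbonyl allylation with an allylbarium reagent, which unlike allyl-magnesium, -zinc or -indium reagents attacks through its unsubstituted α-carbon and keeps its Z geometry at −78 °C, gives the linear homoallylic alcohol from the non-enolisable aldehyde; the new carbinol centre forms unselectively and is removed in the next step.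

Step 17
Reactants: 22 (3Z)-4-methyl-1-{(2R)-2-methyl-6-[(triisopropylsilyl)oxy]chroman-2-yl}-6-(2,6,6-trimethylcyclohex-1-en-1-yl)hex-3-en-1-ol
Product: 24 {[(2R)-2-methyl-2-[(1E,3Z)-4-methyl-6-(2,6,6-trimethylcyclohex-1-en-1-yl)hexa-1,3-dien-1-yl]chroman-6-yl]oxy}triisopropylsilane, via mesylate 23 (not isolated)
Conditions: MsCl, Et3N, CH2Cl2, 0 °C; solvent change to toluene, DBU (3 equiv), 90 °C
Reagents that add atoms: none
Why: Mesylation and base-induced anti E2 elimination can only use the allylic C2' hydrogens (the other neighbour is quaternary), so both epimers converge on the conjugated trans (1E) alkene, and the non-ionising conditions leave the 3Z alkene and C2 alone.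

Step 18
Reactants: 24 {[(2R)-2-methyl-2-[(1E,3Z)-4-methyl-6-(2,6,6-trimethylcyclohex-1-en-1-yl)hexa-1,3-dien-1-yl]chroman-6-yl]oxy}triisopropylsilane
Product: 25 (2R)-2-methyl-2-[(1E,3Z)-4-methyl-6-(2,6,6-trimethylcyclohex-1-en-1-yl)hexa-1,3-dien-1-yl]chroman-6-ol
Conditions: Bu4NF (1.2 equiv), AcOH (1.2 equiv), THF, 0 °C, under argon
Reagents that add atoms: none
Why: Buffered fluoride cleavage of the aryl silyl ether is near neutral, so the acid-sensitive tertiary allylic aryl ether at C2 and the diene are not disturbed.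

**Compound list**
1 | 2-bromo-5-hydroxybenzaldehyde | O=Cc1cc(O)ccc1Br | starting material
2 | 2-bromo-5-[(triisopropylsilyl)oxy]benzaldehyde | O=Cc1cc(O[Si](C(C)C)(C(C)C)C(C)C)ccc1Br | intermediate
3 | {2-bromo-5-[(triisopropylsilyl)oxy]phenyl}methanol | OCc1cc(O[Si](C(C)C)(C(C)C)C(C)C)ccc1Br | intermediate
4 | [4-bromo-3-(bromomethyl)phenoxy]triisopropylsilane | BrCc1cc(O[Si](C(C)C)(C(C)C)C(C)C)ccc1Br | intermediate
5 | 2-methylprop-2-en-1-ol (methallyl alcohol) | CC(=C)CO | starting material
6 | (S)-2-methylglycidol = [(2S)-2-methyloxiran-2-yl]methanol | OC[C@@]1(C)CO1 | intermediate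
7 | [(2R)-2-methyloxiran-2-yl]methyl 4-nitrobenzoate (the 4-nitrobenzoate of 6) | O=C(OC[C@@]1(C)CO1)c1ccc(cc1)[N+](=O)[O-] | intermediate
8 | (2R)-2-[(benzyloxy)methyl]-2-methyloxirane (the benzyl ether of 6) | c1ccccc1COC[C@@]1(C)CO1 | intermediate
9 | {2-bromo-5-[(triisopropylsilyl)oxy]benzyl}magnesium bromide | Br[Mg]Cc1cc(O[Si](C(C)C)(C(C)C)C(C)C)ccc1Br | intermediate
10 | (2R)-1-(benzyloxy)-4-{2-bromo-5-[(triisopropylsilyl)oxy]phenyl}-2-methylbutan-2-ol | c1ccccc1COC[C@@](O)(C)CCc1cc(O[Si](C(C)C)(C(C)C)C(C)C)ccc1Br | intermediate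
11 | {[(2R)-2-[(benzyloxy)methyl]-2-methylchroman-6-yl]oxy}triisopropylsilane | c1ccccc1COC[C@@]1(C)CCc2cc(O[Si](C(C)C)(C(C)C)C(C)C)ccc2O1 | intermediate
12 | {(2R)-2-methyl-6-[(triisopropylsilyl)oxy]chroman-2-yl}methanol | OC[C@@]1(C)CCc2cc(O[Si](C(C)C)(C(C)C)C(C)C)ccc2O1 | intermediate
13 | (2R)-2-methyl-6-[(triisopropylsilyl)oxy]chroman-2-carbaldehyde | O=C[C@@]1(C)CCc2cc(O[Si](C(C)C)(C(C)C)C(C)C)ccc2O1 | intermediate
14 | dihydro-β-ionone = 4-(2,6,6-trimethylcyclohex-1-en-1-yl)butan-2-one | CC(=O)CCC1=C(C)CCCC1(C)C | starting material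
15 | diethyl 4-(2,6,6-trimethylcyclohex-1-en-1-yl)but-1-en-2-yl phosphate | C=C(CCC1=C(C)CCCC1(C)C)OP(=O)(OCC)OCC | intermediate
16 | 2-(but-3-yn-1-yl)-1,3,3-trimethylcyclohex-1-ene | C#CCCC1=C(C)CCCC1(C)C | intermediate
17 | methyl 5-(2,6,6-trimethylcyclohex-1-en-1-yl)pent-2-ynoate | COC(=O)C#CCCC1=C(C)CCCC1(C)C | intermediate
18 | methyl (2Z)-3-methyl-5-(2,6,6-trimethylcyclohex-1-en-1-yl)pent-2-enoate | COC(=O)/C=C(/C)CCC1=C(C)CCCC1(C)C | intermediate
19 | (2Z)-3-methyl-5-(2,6,6-trimethylcyclohex-1-en-1-yl)pent-2-en-1-ol | OC/C=C(/C)CCC1=C(C)CCCC1(C)C | intermediate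
20 | 2-[(3Z)-5-chloro-3-methylpent-3-en-1-yl]-1,3,3-trimethylcyclohex-1-ene | ClC/C=C(/C)CCC1=C(C)CCCC1(C)C | intermediate
21 | [(2Z)-3-methyl-5-(2,6,6-trimethylcyclohex-1-en-1-yl)pent-2-en-1-yl]barium chloride | Cl[Ba]C/C=C(/C)CCC1=C(C)CCCC1(C)C | intermediate
22 | (3Z)-4-methyl-1-{(2R)-2-methyl-6-[(triisopropylsilyl)oxy]chroman-2-yl}-6-(2,6,6-trimethylcyclohex-1-en-1-yl)hex-3-en-1-ol (both C1 epimers) | CC1=C(CC/C(C)=C\CC(O)[C@@]2(C)CCc3cc(O[Si](C(C)C)(C(C)C)C(C)C)ccc3O2)C(C)(C)CCC1 | intermediate
23 | methanesulfonate of 22 | CC1=C(CC/C(C)=C\CC(OS(C)(=O)=O)[C@@]2(C)CCc3cc(O[Si](C(C)C)(C(C)C)C(C)C)ccc3O2)C(C)(C)CCC1 | intermediate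
24 | {[(2R)-2-methyl-2-[(1E,3Z)-4-methyl-6-(2,6,6-trimethylcyclohex-1-en-1-yl)hexa-1,3-dien-1-yl]chroman-6-yl]oxy}triisopropylsilane | CC1=C(CC/C(C)=C\C=C\[C@@]2(C)CCc3cc(O[Si](C(C)C)(C(C)C)C(C)C)ccc3O2)C(C)(C)CCC1 | intermediate
25 | (2R)-2-methyl-2-[(1E,3Z)-4-methyl-6-(2,6,6-trimethylcyclohex-1-en-1-yl)hexa-1,3-dien-1-yl]chroman-6-ol | CC1=C(CC/C(C)=C\C=C\[C@@]2(C)CCc3cc(O)ccc3O2)C(C)(C)CCC1 | target

**Step count and risk**
Total: 18 steps. Longest linear sequence: 10 steps (steps 1, 2, 3, 7, 8, 9, 10, 16, 17, 18; the branch from methallyl alcohol through steps 4, 5, 6 is equally long).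

The three steps most likely to fail:

First, step 16. It is the least routine operation: it needs freshly made activated barium, and any γ-attack or Z to E leakage there cannot be corrected later. The fallback replaces allylation and dehydration by a Julia–Lythgoe olefination; it sets out from chloride 20 (used with aldehyde 13) and comes back at 24. PhSO2Na in DMF converts 20 into the allylic sulfone {[(2Z)-3-methyl-5-(2,6,6-trimethylcyclohex-1-en-1-yl)pent-2-en-1-yl]sulfonyl}benzene F1. Its α-lithio derivative (nBuLi, THF, −78 °C) keeps the charge next to sulfur and so keeps the Z alkene; it is added to 13 and the alkoxide is acetylated in the flask (Ac2O) to give the β-acetoxy sulfone F2. Sodium amalgam Na(Hg) with Na2HPO4 in MeOH/THF at −20 °C then gives 24 by reductive elimination, trans-selectively.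

Second, step 17. The carbinol is flanked by a quaternary carbon, so mesylation or the E2 step may be slow and some ionisation is possible. The fallback makes the C1'=C2' bond by enolisation in place of elimination; it sets out from 22 and comes back at 24. Dess–Martin oxidation of 22 gives the β,γ-unsaturated ketone F3. KN(SiMe3)2 in THF at −78 °C followed by PhNTf2 gives the (1Z,3Z)-dienyl triflate F4, the bulky tertiary substituent enforcing the Z enolate. Pd(OAc)2/PPh3 with Bu3N and HCO2H in DMF at 60 °C replaces the triflate by hydrogen with retention, which is the (1E) alkene of 24.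

Third, step 13. The whole route depends on its Z:E ratio, which falls if the vinylcopper warms before protonation. The fallback builds the same alkene by cross-coupling on a stereodefined enol triflate; it sets out from 14 and comes back at 18. NaH and dimethyl carbonate in THF at reflux (Claisen-type C-acylation at the methyl group) give the β-keto ester methyl 3-oxo-5-(2,6,6-trimethylcyclohex-1-en-1-yl)pentanoate F5. Tf2O with aqueous Me4NOH in toluene (non-chelating conditions) gives the (E)-enol triflate F6. Negishi methylation (MeZnCl, Pd(PPh3)4, THF, rt) with retention gives 18.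

**Further compounds**
F1 | step 16 | {[(2Z)-3-methyl-5-(2,6,6-trimethylcyclohex-1-en-1-yl)pent-2-en-1-yl]sulfonyl}benzene | O=S(=O)(C/C=C(/C)CCC1=C(C)CCCC1(C)C)c1ccccc1
F2 | step 16 | (3Z)-4-methyl-1-{(2R)-2-methyl-6-[(triisopropylsilyl)oxy]chroman-2-yl}-2-(phenylsulfonyl)-6-(2,6,6-trimethylcyclohex-1-en-1-yl)hex-3-en-1-yl acetate (diastereomer mixture) | CC1=C(CC/C(C)=C\C(C(OC(C)=O)[C@@]2(C)CCc3cc(O[Si](C(C)C)(C(C)C)C(C)C)ccc3O2)S(=O)(=O)c2ccccc2)C(C)(C)CCC1
F3 | step 17 | (3Z)-4-methyl-1-{(2R)-2-methyl-6-[(triisopropylsilyl)oxy]chroman-2-yl}-6-(2,6,6-trimethylcyclohex-1-en-1-yl)hex-3-en-1-one | CC1=C(CC/C(C)=C\CC(=O)[C@@]2(C)CCc3cc(O[Si](C(C)C)(C(C)C)C(C)C)ccc3O2)C(C)(C)CCC1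
F4 | step 17 | (1Z,3Z)-4-methyl-1-{(2R)-2-methyl-6-[(triisopropylsilyl)oxy]chroman-2-yl}-6-(2,6,6-trimethylcyclohex-1-en-1-yl)hexa-1,3-dien-1-yl trifluoromethanesulfonate | CC1=C(CC/C(C)=C\C=C(/OS(=O)(=O)C(F)(F)F)[C@@]2(C)CCc3cc(O[Si](C(C)C)(C(C)C)C(C)C)ccc3O2)C(C)(C)CCC1
F5 | step 13 | methyl 3-oxo-5-(2,6,6-trimethylcyclohex-1-en-1-yl)pentanoate | COC(=O)CC(=O)CCC1=C(C)CCCC1(C)C
F6 | step 13 | methyl (2E)-5-(2,6,6-trimethylcyclohex-1-en-1-yl)-3-{[(trifluoromethyl)sulfonyl]oxy}pent-2-enoate | COC(=O)/C=C(/OS(=O)(=O)C(F)(F)F)CCC1=C(C)CCCC1(C)C
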